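Slowness shows in Sunday's run once E has formed: E already reads 14.1% after 0.500 min, yet Z reads 24.4% only at 6.00 min.

| setting | Sunday's | flask |
|---|---|---|
| L | 2.7 M | 2.7 M |
| Q | 0.94 M | 1.89 M |
| remark | run made earlier |  |
| time |  | 10 min |

Sunday's run (percent of the L charged)

| time / min | Z / % | E / % |
|---|---|---|
| 0.500 | 2.1 | 14.1 |
| 1.00 | 3.2 | 14.5 |
| 2.50 | 13.2 | 12.0 |
| 6.00 | 24.4 | 5.3 |

(each reading ± 0.5 percentage points)

* the state of affairs at 10 min: stopped, and by what, or still going (forward and back rates have come level / all of L has reacted / it is still moving / Q has run out first)
* Z at 10 min, in percent of the L charged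
* E at 10 min, in percent of the L charged

- the reaction counts as stopped when no species that holds the L changes by six tenths of a point or more over the second half of the time

Take E to hold one L and one Q, and Z to keep them. Q is the limiting reagent in the flask. Call the pool the Q not yet in Z, free or in E. If E turns into Z at k per minute, and E is a steady share s of the pool, the pool falls in a pseudo-first-order way:

pool at time t = charged Q × exp(−k·s·t)

Sunday's last two readings put the pool at 0.584 M and 0.281 M, with a share s = 0.540. Two columns then give k separately:

from the fall of the pool (Z readings): k = 0.386 /min

from the fall of E (E readings): k = 0.432 /min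

The two stand close, so their mean is kept: k = 0.409 /min.

The ratio of E to free Q is taken to grow with free L. Sunday's free L, averaged over those last two readings, comes to about 1.96 M. In the flask, with the pool half gone, it is about 1.24 M, so the flask's share is 0.427. At 10 min this reckoning gives:

pool = 0.329 M, Z = 57.8%, E = 5.20%

By this reckoning Z in the flask still gains 17 percentage points over the second half, so the reckoning has the flask still moving.

The forecast gives Z 53% (45% to 60%) and E 5.5% (3% to 9%), and for the end state it is still moving, on the grounds that “Z is still gaining about 2 points per minute”; its Z is lower than this reckoning's.

The state of the flask at 10 min is this: it is still moving, with Z 56.2% and E 4.97%, and its largest change over the second half is 16 points. The pool left is therefore 0.373 M. With k = 0.409 /min that means a mean share of 0.397, a little less than the 0.427 reckoned.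

    E → Z (k = 0.00669 /s)
    L + Q ⇌ E (K = 0.670 /M, k = 0.0106 /M/s)

In a neighbour flask with 1.1 M of Q, L and the time as in the flask, free L halfway is reckoned at about 1.85 M and the share at 0.526, so the same k gives Z 36.0% and E 2.49%. The neighbour flask itself stands at Z 35.0% and E 2.77%.

(The runs were computed for substances that don't exist, noise included.)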